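**Retrosynthetic overview**
- The target comes from its tri-O-benzyl ether by one global O-debenzylation.
- The C3–C1' bond joins two carbons that are both innately nucleophilic. The ketone alpha carbon of an o-hydroxyaryl enaminone is made electrophilic with trivalent iodine (an enolonium equivalent), and a ring B arene C–H attacks it.
- Ring C is the only ring built. It closes in the same flask, by phenol O attack on the iminium carbon and then loss of Me2NH. Rings A and B are bought.
- The enaminone comes from phloroacetophenone by selective dibenzylation and then DMF-DMA. The arene comes from 2,4,6-trimethoxyphenol and BnBr.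

**Assumption:** the SMILES shows no stereocentre and no specified axis, so the target is treated as achiral and no configuration has to be set.

**Step 1**
Reactants: 1 2,4,6-trihydroxyacetophenone
Product: 2 1-[2,4-bis(benzyloxy)-6-hydroxyphenyl]ethan-1-one
Conditions: BnBr (2.05 equiv), K2CO3 (2.2 equiv), DMF, 0 °C to rt, 16 h
Reagents that add atoms: benzyl bromide, BrCc1ccccc1
Why: Williamson etherification, in which the hydroxyl hydrogen-bonded to the acetyl carbonyl is the least nucleophilic, so two equivalents of BnBr stop at the dibenzyl ether.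

**Step 2**
Reactants: 2 1-[2,4-bis(benzyloxy)-6-hydroxyphenyl]ethan-1-one
Product: 3 (E)-1-[2,4-bis(benzyloxy)-6-hydroxyphenyl]-3-(dimethylamino)prop-2-en-1-one
Conditions: DMF-DMA (3 equiv), toluene, 95 °C, 3 h
Reagents that add atoms: N,N-dimethylformamide dimethyl acetal, COC(OC)N(C)C
Why: Formamide-acetal condensation at the acidic acetyl CH3 with loss of two MeOH gives the thermodynamic E push–pull enaminone and leaves the chelated phenol untouched.

**Step 3**
Reactants: 4 2,4,6-trimethoxyphenol
Product: 5 2-(benzyloxy)-1,3,5-trimethoxybenzene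
Conditions: BnBr (1.1 equiv), K2CO3 (1.5 equiv), DMF, N2, rt, 6 h
Reagents that add atoms: benzyl bromide, BrCc1ccccc1
Why: Williamson etherification masks the oxidation-sensitive phenol and leaves two symmetry-equivalent C–H positions, each activated by three methoxy groups.

**Step 4**
Reactants: 3 (E)-1-[2,4-bis(benzyloxy)-6-hydroxyphenyl]-3-(dimethylamino)prop-2-en-1-one; 5 2-(benzyloxy)-1,3,5-trimethoxybenzene
Product: 8 5,7-bis(benzyloxy)-3-[3-(benzyloxy)-2,4,6-trimethoxyphenyl]-4H-chromen-4-one, via iodanyl aminal 6 (not isolated), via aminoisoflavanone 7 (not isolated)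
Conditions: PhI(OCOCF3)2 (1.05 equiv), CH2Cl2/(CF3)2CHOH 9:1, −40 °C, 5 min; then 5 (2.5 equiv), −40 °C to rt, 3 h; aq NaHCO3 work-up
Reagents that add atoms: none
Why: Proposed new method: the enaminone alpha carbon attacks trivalent iodine and the ortho phenol closes on the resulting iminium to give alpha-iodanyl ketone 6, whose alpha carbon is now electrophilic; the free C–H of 5 displaces iodobenzene in a Friedel–Crafts-type substitution to give 7, and acid-assisted E1cB loss of Me2NH erases the transient C2/C3 stereocentres and delivers 8; should 6 first collapse to a chromon-3-yl iodonium salt and 5 add at C2, the known hypervalent-iodine flavanone-to-isoflavone 1,2-aryl shift leads to the same product; the closest known reaction types are metal-free alpha-arylation of ketones through preformed enolonium species and PhI(OAc)2-mediated alpha-acyloxylation with chromone annulation of o-hydroxyaryl enaminones.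

**Step 5**
Reactants: 8 5,7-bis(benzyloxy)-3-[3-(benzyloxy)-2,4,6-trimethoxyphenyl]-4H-chromen-4-one
Product: 9 5,7-dihydroxy-3-(3-hydroxy-2,4,6-trimethoxyphenyl)-4H-chromen-4-one
Conditions: H2 (1 atm), 10% Pd/C, EtOAc/MeOH 1:1, rt, stopped after uptake of 3 equiv H2
Reagents that add atoms: none
Why: Catalytic hydrogenolysis cleaves all three aryl benzyl ethers, while the C2=C3 bond of the vinylogous ester, shielded by the di-ortho-methoxy aryl group, is reduced far more slowly.

**Compound list**
1 | 2,4,6-trihydroxyacetophenone | CC(=O)c1c(O)cc(O)cc1O | starting material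
2 | 1-[2,4-bis(benzyloxy)-6-hydroxyphenyl]ethan-1-one | CC(=O)c1c(O)cc(OCc2ccccc2)cc1OCc1ccccc1 | intermediate
3 | (E)-1-[2,4-bis(benzyloxy)-6-hydroxyphenyl]-3-(dimethylamino)prop-2-en-1-one | CN(C)/C=C/C(=O)c1c(O)cc(OCc2ccccc2)cc1OCc1ccccc1 | intermediate
4 | 2,4,6-trimethoxyphenol | COc1cc(OC)c(O)c(OC)c1 | starting material
5 | 2-(benzyloxy)-1,3,5-trimethoxybenzene | COc1cc(OC)c(OCc2ccccc2)c(OC)c1 | intermediate
6 | 5,7-bis(benzyloxy)-2-(dimethylamino)-3-[phenyl(trifluoroacetoxy)-λ3-iodanyl]chroman-4-one (diastereomer mixture, enolonium equivalent) | CN(C)C1Oc2cc(OCc3ccccc3)cc(OCc3ccccc3)c2C(=O)C1I(c4ccccc4)OC(=O)C(F)(F)F | intermediate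
7 | 5,7-bis(benzyloxy)-3-[3-(benzyloxy)-2,4,6-trimethoxyphenyl]-2-(dimethylamino)chroman-4-one (diastereomer mixture) | CN(C)C1Oc2cc(OCc3ccccc3)cc(OCc3ccccc3)c2C(=O)C1c4c(OC)cc(OC)c(OCc5ccccc5)c4OC | intermediate
8 | 5,7-bis(benzyloxy)-3-[3-(benzyloxy)-2,4,6-trimethoxyphenyl]-4H-chromen-4-one | COc1cc(OC)c(-c2coc3cc(OCc4ccccc4)cc(OCc4ccccc4)c3c2=O)c(OC)c1OCc1ccccc1 | intermediate
9 | 5,7-dihydroxy-3-(3-hydroxy-2,4,6-trimethoxyphenyl)-4H-chromen-4-one (CNP0211564.0) | COc1cc(OC)c(-c2coc3cc(O)cc(O)c3c2=O)c(OC)c1O | target

**Total step count:** 5.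
**Longest linear sequence:** 4 steps (1 → 2 → 3 → 8 → 9).

**Steps most likely to fail**

**Step 4.** Four things can go wrong:
- Trifluoroacetate captures 6 and gives a 3-oxygenated chromone.
- The phenol O attacks the alpha carbon and gives a coumaranone.
- 6 dies as a chromon-3-yl iodonium salt.
- Leftover oxidant oxidises 5.

The fallback sets out from 2, uses 5, and returns at 8. It moves the bond formation to the acetophenone stage and builds ring C afterwards. Compound 2 is silylated with TMSOTf/Et3N in CH2Cl2 to 1-[2,4-bis(benzyloxy)-6-(trimethylsilyloxy)phenyl]-1-(trimethylsilyloxy)ethene F1. This is added at −78 °C to premixed PhI(OH)OTs/BF3·OEt2 in CH2Cl2 to preform the enolonium species. Adding 5 and warming gives the deoxybenzoin 1-[2,4-bis(benzyloxy)-6-hydroxyphenyl]-2-[3-(benzyloxy)-2,4,6-trimethoxyphenyl]ethan-1-one F2. Heating F2 with DMF-DMA, followed by a brief acid treatment, installs C2 and closes ring C to give 8.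

**Step 5.** The risk is saturation of C2=C3 to the isoflavanone before the hindered 3'-O-benzyl group has gone. The fallback sets out from 8 and returns at 9. It gives up reduction altogether. The benzyl groups are transferred as cations from the BCl3-activated ethers to pentamethylbenzene as scavenger arene (CH2Cl2, −78 °C, MeOH quench), and the methyl ethers survive at this temperature. This fallback makes no new compound (F0).

**Step 1.** The risks are C-benzylation of the phloroglucinol ring and mixtures of mono-, di- and tri-ethers. The fallback sets out from 1 and returns at 2. It over-protects and then deprotects selectively. Exhaustive benzylation (BnBr 3.5 equiv, K2CO3, DMF, 60 °C) gives 1-[2,4,6-tris(benzyloxy)phenyl]ethan-1-one F3. BCl3 (1.0 equiv, CH2Cl2, −78 °C), chelated to the ketone, then removes one ortho benzyl group to give 2.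

**Further compounds**
F1 | step 4 | 1-[2,4-bis(benzyloxy)-6-(trimethylsilyloxy)phenyl]-1-(trimethylsilyloxy)ethene | C=C(O[Si](C)(C)C)c1c(O[Si](C)(C)C)cc(OCc2ccccc2)cc1OCc1ccccc1
F2 | step 4 | 1-[2,4-bis(benzyloxy)-6-hydroxyphenyl]-2-[3-(benzyloxy)-2,4,6-trimethoxyphenyl]ethan-1-one | O=C(Cc1c(OC)cc(OC)c(OCc2ccccc2)c1OC)c1c(O)cc(OCc2ccccc2)cc1OCc1ccccc1
F0 | step 5 | none | none
F3 | step 1 | 1-[2,4,6-tris(benzyloxy)phenyl]ethan-1-one | CC(=O)c1c(OCc2ccccc2)cc(OCc2ccccc2)cc1OCc1ccccc1
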